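**Assumption and notation (one line):** 1, 14, 23 and (+)-Ipc2BOMe are taken as catalogue compounds; chain atoms carry the target numbers C1 (amide C=O) to C15 (benzylic carbinol); the target is read as 2E,6S,7S,8E,10S,11R,12S,14S,15R; ArTBS = 3-(tert-butyldimethylsilyloxy)-5-nitrophenyl.

## Retrosynthetic overview
1. The only ring of the target, the 19-membered anilide, is closed last by N-acylation of the free aniline with the C1 thioester (N-acetylcysteamine, SNAC) of the fully unprotected seco chain, as in amide-synthase chain release.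
2. The seco chain is grown in the polyketide direction (C15 → C1) from an AHBA-type starter, 3-hydroxy-5-nitrobenzaldehyde (nitro = masked aniline).
3. C14/C15 come from a syn-crotylboration; C11 and the C12 methoxy group come from hydroformylation to a temporary δ-lactone, followed by face-selective enolate hydroxylation and O-methylation.
4. C10/C11 come from a substrate-controlled (Z)-crotylboration of the lactol with the commercial pinacol boronate, C8=C9 from cross-metathesis with methacrolein, C6/C7 from a γ-methoxyallylboration, and C1–C3 from a B-alkyl Suzuki coupling with an iodo-acrylic SNAC thioester.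
5. Ring order: temporary δ-lactone/lactol (steps 3–8, opened again), then the macrolactam (step 14).

## Route

Step 1
Reactants: 1 3-hydroxy-5-nitrobenzaldehyde
Product: 2 3-(tert-butyldimethylsilyloxy)-5-nitrobenzaldehyde
Conditions: TBSCl, imidazole, DMF, 0 °C → rt
Reagents that add atoms: tert-butyldimethylsilyl chloride, CC(C)(C)[Si](C)(C)Cl
Why: Standard phenol silylation masks the acidic ArOH for the organoborane, enolate and O-methylation steps and creates no stereocentre.

Step 2
Reactants: 2 3-(tert-butyldimethylsilyloxy)-5-nitrobenzaldehyde; 3 cis-2-butene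
Product: 6 (1R,2S)-1-ArTBS-2-methylbut-3-en-1-ol, via (Z)-crotylpotassium 4 (not isolated), via (Z)-crotyldiisopinocampheylborane 5 (not isolated)
Conditions: cis-2-butene, KOt-Bu, n-BuLi, THF, −78 → −45 °C; (+)-Ipc2BOMe [from (−)-α-pinene], −78 °C; BF3·OEt2; then 2, −78 °C, 4 h; ethanolamine, rt
Reagents that add atoms: none
Why: Brown asymmetric crotylboration through a chair Zimmerman–Traxler transition state, in which the Z reagent gives the 14,15-syn product and the Ipc groups of the (−)-α-pinene series direct attack to the Re face of the aldehyde (15R, 14S).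

Step 3
Reactants: 6 (1R,2S)-1-ArTBS-2-methylbut-3-en-1-ol
Product: 8 (5S,6R)-6-ArTBS-5-methyltetrahydro-2H-pyran-2-ol (anomer mixture), via hydroxy aldehyde 7 (not isolated)
Conditions: Rh(acac)(CO)2 (1 mol%), Xantphos (3 mol%), CO/H2 (1:1, 10 bar), toluene, 70 °C
Reagents that add atoms: carbon monoxide, [C-]#[O+]
Why: Linear-selective rhodium-catalysed hydroformylation (wide-bite-angle ligand plus allylic branching) places C11 on the terminal carbon and the δ-hydroxy aldehyde closes to the six-membered lactol, the only new centre being the uncontrolled anomeric one that is removed in step 4.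

Step 4
Reactants: 8 (5S,6R)-6-ArTBS-5-methyltetrahydro-2H-pyran-2-ol
Product: 9 (5S,6R)-6-ArTBS-5-methyltetrahydro-2H-pyran-2-one
Conditions: TEMPO (10 mol%), PhI(OAc)2, CH2Cl2, rt
Reagents that add atoms: none
Why: Oxoammonium (TEMPO) oxidation of a lactol to the δ-lactone, which leaves C14 and C15 untouched.

Step 5
Reactants: 9 (5S,6R)-6-ArTBS-5-methyltetrahydro-2H-pyran-2-one
Product: 11 (3S,5S,6R)-6-ArTBS-3-hydroxy-5-methyltetrahydro-2H-pyran-2-one, via potassium enolate 10 (not isolated)
Conditions: KN(SiMe3)2, THF, −78 °C, 20 min; 2-(phenylsulfonyl)-3-phenyloxaziridine, −78 °C; aqueous NH4Cl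
Reagents that add atoms: 2-(phenylsulfonyl)-3-phenyloxaziridine, O=S(=O)(c1ccccc1)N1OC1c1ccccc1
Why: Davis enolate hydroxylation in which the half-chair enolate holds the aryl group pseudo-equatorial and the cis C14 methyl pseudo-axial, so the oxidant attacks C12 anti to that methyl and gives the 3,5-trans (12S) alcohol, which is also the more stable equatorial epimer.

Step 6
Reactants: 11 (3S,5S,6R)-6-ArTBS-3-hydroxy-5-methyltetrahydro-2H-pyran-2-one
Product: 12 (3S,5S,6R)-6-ArTBS-3-methoxy-5-methyltetrahydro-2H-pyran-2-one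
Conditions: MeI (10 equiv), Ag2O, 4 Å MS, MeCN, 40 °C, dark
Reagents that add atoms: iodomethane, CI
Why: Purdie methylation etherifies the α-hydroxy lactone without strong base, so C12 is not epimerised and the lactone is not opened, while the silyl ether keeps the phenol from being methylated.

Step 7
Reactants: 12 (3S,5S,6R)-6-ArTBS-3-methoxy-5-methyltetrahydro-2H-pyran-2-one
Product: 13 (3S,5S,6R)-6-ArTBS-3-methoxy-5-methyltetrahydro-2H-pyran-2-ol (anomer mixture)
Conditions: i-Bu2AlH (1.1 equiv), CH2Cl2, −78 °C; aqueous KNaC4H4O6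
Reagents that add atoms: none
Why: Low-temperature DIBAL-H half-reduction stops at the aluminium lactolate and delivers the lactol as a masked α-methoxy aldehyde with the C15 hydroxyl internally protected, the nitro group being inert at −78 °C.

Step 8
Reactants: 13 (3S,5S,6R)-6-ArTBS-3-methoxy-5-methyltetrahydro-2H-pyran-2-ol; 14 (Z)-crotylboronic acid pinacol ester
Product: 16 (3S,4R,5S,7S,8R)-8-ArTBS-5-methoxy-3,7-dimethyloct-1-ene-4,8-diol, via open-chain hydroxy aldehyde 15 (not isolated)
Conditions: 14 (3 equiv), 4 Å MS, toluene (2 M), rt → 45 °C, 72 h; N(CH2CH2OH)3, rt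
Reagents that add atoms: none
Why: Hoffmann-type (type I) crotylboration of the lactol through its open-chain tautomer via a chair Zimmerman–Traxler transition state, in which the Z boronate gives the 10,11-syn relationship and, as is general for (Z)-crotylboronates with α-alkoxy aldehydes, the Felkin/Cornforth arrangement that keeps the Z-methyl group away from the C12 methoxy group gives the 11,12-anti adduct (10S, 11R), the minor diastereomer being removed by chromatography.

Step 9
Reactants: 16 (3S,4R,5S,7S,8R)-8-ArTBS-5-methoxy-3,7-dimethyloct-1-ene-4,8-diol; 17 methacrolein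
Product: 18 (2E,4S,5R,6S,8S,9R)-9-ArTBS-5,9-dihydroxy-6-methoxy-2,4,8-trimethylnon-2-enal
Conditions: second-generation Hoveyda–Grubbs catalyst RuCl2(H2IMes)(=CH-C6H4-2-O-i-Pr) (10 mol%), methacrolein (10 equiv), CH2Cl2, 40 °C
Reagents that add atoms: none
Why: Olefin cross-metathesis of the monosubstituted alkene with excess methacrolein gives the thermodynamically favoured (E)-trisubstituted enal (C8=C9) and tolerates the free diol, the nitro group and the aryl silyl ether.

Step 10
Reactants: 18 (2E,4S,5R,6S,8S,9R)-9-ArTBS-5,9-dihydroxy-6-methoxy-2,4,8-trimethylnon-2-enal; 19 allyl methyl ether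
Product: 22 (3S,4S,5E,7S,8R,9S,11S,12R)-12-ArTBS-3,9-dimethoxy-5,7,11-trimethyldodeca-1,5-diene-4,8,12-triol, via (Z)-3-methoxyallyllithium 20 (not isolated), via (Z)-3-methoxyallyldiisopinocampheylborane 21 (not isolated)
Conditions: allyl methyl ether, s-BuLi, THF, −78 °C; (+)-Ipc2BOMe; BF3·OEt2; then 18 (reagent 4 equiv), −78 °C, 4 h; ethanolamine, rt
Reagents that add atoms: none
Why: Brown γ-methoxyallylboration in which the chelated Z allyl anion leads through a chair transition state to the syn C6-methoxy/C7-hydroxy pair and the Ipc groups direct Re-face attack on the enal (7S, 6S), with excess reagent covering the two free hydroxyls.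

Step 11
Reactants: 23 (E)-3-iodo-2-methylprop-2-enoic acid; 24 N-acetylcysteamine
Product: 25 S-(2-acetamidoethyl) (E)-3-iodo-2-methylprop-2-enethioate
Conditions: EDC·HCl, DMAP (5 mol%), CH2Cl2, 0 °C → rt
Reagents that add atoms: none
Why: Carbodiimide (Steglich-type) thioesterification, in which the thiol attacks the O-acylisourea faster than it can add to the α-methyl-deactivated iodo-enoate, so the E geometry is kept.

Step 12
Reactants: 22 (3S,4S,5E,7S,8R,9S,11S,12R)-12-ArTBS-3,9-dimethoxy-5,7,11-trimethyldodeca-1,5-diene-4,8,12-triol; 25 S-(2-acetamidoethyl) (E)-3-iodo-2-methylprop-2-enethioate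
Product: 28 S-(2-acetamidoethyl) (2E,6S,7S,8E,10S,11R,12S,14S,15R)-7,11,15-trihydroxy-15-(3-hydroxy-5-nitrophenyl)-6,12-dimethoxy-2,8,10,14-tetramethylpentadeca-2,8-dienethioate, via B-alkyl-9-BBN borane 26 (not isolated), via coupled aryl silyl ether 27 (not isolated)
Conditions: 9-BBN (6 equiv), THF, 0 °C → rt; H2O; then 25, Pd(dppf)Cl2 (10 mol%), AsPh3, Cs2CO3, DMF/H2O, rt, 12 h
Reagents that add atoms: none
Why: 9-BBN hydroborates only the terminal vinyl group (boron on C4, trisubstituted alkene inert), and B-alkyl Suzuki–Miyaura coupling then joins C4 to C3 with retention of the E geometry because zerovalent palladium inserts into the C–I bond far faster than into the thioester C–S bond, while Cs2CO3 in wet DMF removes the electron-poor aryl silyl ether in the same pot.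

Step 13
Reactants: 28 seco nitro SNAC thioester (name as in step 12)
Product: 29 S-(2-acetamidoethyl) (2E,6S,7S,8E,10S,11R,12S,14S,15R)-15-(3-amino-5-hydroxyphenyl)-7,11,15-trihydroxy-6,12-dimethoxy-2,8,10,14-tetramethylpentadeca-2,8-dienethioate
Conditions: Zn dust, NH4Cl, THF/EtOH/H2O, rt
Reagents that add atoms: none
Why: Zn/NH4Cl dissolving-metal reduction of the nitroarene to the aniline under near-neutral conditions leaves both alkenes, the thioester and the benzylic and allylic alcohols untouched.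

Step 14
Reactants: 29 seco amino SNAC thioester (name as in step 13)
Product: 31 (2E,6S,7S,8E,10S,11R,12S,14S,15R)-7,11,15-trihydroxy-6,12-dimethoxy-2,8,10,14-tetramethylpentadeca-2,8-dienoic acid lactam formed to the 3-amino group of its 15-(3-amino-5-hydroxyphenyl) substituent (CNP0366451.1), via OAt active ester 30 (not isolated)
Conditions: AgOCOCF3 (3 equiv), HOAt (6 equiv), 2,6-lutidine, DMF, 0.5 mM (29 added over 12 h), rt → 45 °C, dark
Reagents that add atoms: none
Why: Silver-assisted thioester aminolysis (the activation used for peptide thioester segment coupling) run as a high-dilution macrolactamization, in which thiophilic Ag+ converts the SNAC thioester into the OAt ester that acylates the aniline but not the unactivated secondary alcohols (the C7 hydroxyl would have to form an eight-membered ring across the E-C2=C3 bond), so the 19-membered lactam closes without any hydroxyl protection and no stereocentre is touched.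

## Compound list
1 | 3-hydroxy-5-nitrobenzaldehyde | O=Cc1cc(O)cc([N+](=O)[O-])c1 | starting material
2 | 3-(tert-butyldimethylsilyloxy)-5-nitrobenzaldehyde | O=Cc1cc(O[Si](C)(C)C(C)(C)C)cc([N+](=O)[O-])c1 | intermediate
3 | cis-2-butene | C/C=C\C | starting material
4 | (Z)-crotylpotassium | [K+].C/C=C\[CH2-] | intermediate
5 | (Z)-crotyldiisopinocampheylborane, Ipc groups of the (−)-α-pinene series | C/C=C\CB([C@H]1C[C@H]2C[C@@H]([C@@H]1C)C2(C)C)[C@H]1C[C@H]2C[C@@H]([C@@H]1C)C2(C)C | intermediate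
6 | (1R,2S)-1-ArTBS-2-methylbut-3-en-1-ol (C12–C15; 14S,15R) | C=C[C@H](C)[C@@H](O)c1cc(O[Si](C)(C)C(C)(C)C)cc([N+](=O)[O-])c1 | intermediate
7 | (4S,5R)-5-ArTBS-5-hydroxy-4-methylpentanal | O=CCC[C@H](C)[C@@H](O)c1cc(O[Si](C)(C)C(C)(C)C)cc([N+](=O)[O-])c1 | intermediate
8 | (5S,6R)-6-ArTBS-5-methyltetrahydro-2H-pyran-2-ol, anomer mixture | OC1CC[C@H](C)[C@H](c2cc(O[Si](C)(C)C(C)(C)C)cc([N+](=O)[O-])c2)O1 | intermediate
9 | (5S,6R)-6-ArTBS-5-methyltetrahydro-2H-pyran-2-one | O=C1CC[C@H](C)[C@H](c2cc(O[Si](C)(C)C(C)(C)C)cc([N+](=O)[O-])c2)O1 | intermediate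
10 | potassium enolate of 9 | [K+].[O-]C1=CC[C@H](C)[C@H](c2cc(O[Si](C)(C)C(C)(C)C)cc([N+](=O)[O-])c2)O1 | intermediate
11 | (3S,5S,6R)-6-ArTBS-3-hydroxy-5-methyltetrahydro-2H-pyran-2-one | O=C1[C@@H](O)C[C@H](C)[C@H](c2cc(O[Si](C)(C)C(C)(C)C)cc([N+](=O)[O-])c2)O1 | intermediate
12 | (3S,5S,6R)-6-ArTBS-3-methoxy-5-methyltetrahydro-2H-pyran-2-one | O=C1[C@@H](OC)C[C@H](C)[C@H](c2cc(O[Si](C)(C)C(C)(C)C)cc([N+](=O)[O-])c2)O1 | intermediate
13 | (3S,5S,6R)-6-ArTBS-3-methoxy-5-methyltetrahydro-2H-pyran-2-ol, anomer mixture | OC1[C@@H](OC)C[C@H](C)[C@H](c2cc(O[Si](C)(C)C(C)(C)C)cc([N+](=O)[O-])c2)O1 | intermediate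
14 | (Z)-crotylboronic acid pinacol ester, 2-[(Z)-but-2-enyl]-4,4,5,5-tetramethyl-1,3,2-dioxaborolane | C/C=C\CB1OC(C)(C)C(C)(C)O1 | starting material
15 | (2S,4S,5R)-5-ArTBS-5-hydroxy-2-methoxy-4-methylpentanal | O=C[C@@H](OC)C[C@H](C)[C@@H](O)c1cc(O[Si](C)(C)C(C)(C)C)cc([N+](=O)[O-])c1 | intermediate
16 | (3S,4R,5S,7S,8R)-8-ArTBS-5-methoxy-3,7-dimethyloct-1-ene-4,8-diol (C9–C15) | C=C[C@H](C)[C@@H](O)[C@@H](OC)C[C@H](C)[C@@H](O)c1cc(O[Si](C)(C)C(C)(C)C)cc([N+](=O)[O-])c1 | intermediate
17 | methacrolein | C=C(C)C=O | starting material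
18 | (2E,4S,5R,6S,8S,9R)-9-ArTBS-5,9-dihydroxy-6-methoxy-2,4,8-trimethylnon-2-enal (C7–C15) | O=C/C(C)=C/[C@H](C)[C@@H](O)[C@@H](OC)C[C@H](C)[C@@H](O)c1cc(O[Si](C)(C)C(C)(C)C)cc([N+](=O)[O-])c1 | intermediate
19 | allyl methyl ether | C=CCOC | starting material
20 | (Z)-3-methoxyallyllithium | [Li+].CO/C=C\[CH2-] | intermediate
21 | (Z)-3-methoxyallyldiisopinocampheylborane, Ipc groups of the (−)-α-pinene series | CO/C=C\CB([C@H]1C[C@H]2C[C@@H]([C@@H]1C)C2(C)C)[C@H]1C[C@H]2C[C@@H]([C@@H]1C)C2(C)C | intermediate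
22 | (3S,4S,5E,7S,8R,9S,11S,12R)-12-ArTBS-3,9-dimethoxy-5,7,11-trimethyldodeca-1,5-diene-4,8,12-triol (C4–C15) | C=C[C@H](OC)[C@@H](O)/C(C)=C/[C@H](C)[C@@H](O)[C@@H](OC)C[C@H](C)[C@@H](O)c1cc(O[Si](C)(C)C(C)(C)C)cc([N+](=O)[O-])c1 | intermediate
23 | (E)-3-iodo-2-methylprop-2-enoic acid | OC(=O)/C(C)=C/I | starting material
24 | N-acetylcysteamine | CC(=O)NCCS | starting material
25 | S-(2-acetamidoethyl) (E)-3-iodo-2-methylprop-2-enethioate | CC(=O)NCCSC(=O)/C(C)=C/I | intermediate
26 | B-alkyl-9-BBN borane of 22, boron on C4 | B1(C2CCCC1CCC2)CC[C@H](OC)[C@@H](O)/C(C)=C/[C@H](C)[C@@H](O)[C@@H](OC)C[C@H](C)[C@@H](O)c1cc(O[Si](C)(C)C(C)(C)C)cc([N+](=O)[O-])c1 | intermediate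
27 | seco nitro SNAC thioester, aryl TBS ether (2E,6S,7S,8E,10S,11R,12S,14S,15R) | CC(=O)NCCSC(=O)/C(C)=C/CC[C@H](OC)[C@@H](O)/C(C)=C/[C@H](C)[C@@H](O)[C@@H](OC)C[C@H](C)[C@@H](O)c1cc(O[Si](C)(C)C(C)(C)C)cc([N+](=O)[O-])c1 | intermediate
28 | seco nitro SNAC thioester, free phenol (2E,6S,7S,8E,10S,11R,12S,14S,15R) | CC(=O)NCCSC(=O)/C(C)=C/CC[C@H](OC)[C@@H](O)/C(C)=C/[C@H](C)[C@@H](O)[C@@H](OC)C[C@H](C)[C@@H](O)c1cc(O)cc([N+](=O)[O-])c1 | intermediate
29 | seco amino SNAC thioester (2E,6S,7S,8E,10S,11R,12S,14S,15R) | CC(=O)NCCSC(=O)/C(C)=C/CC[C@H](OC)[C@@H](O)/C(C)=C/[C@H](C)[C@@H](O)[C@@H](OC)C[C@H](C)[C@@H](O)c1cc(O)cc(N)c1 | intermediate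
30 | 7-azabenzotriazol-1-yl (OAt) ester of the seco amino acid | O=C(On1nnc2cccnc12)/C(C)=C/CC[C@H](OC)[C@@H](O)/C(C)=C/[C@H](C)[C@@H](O)[C@@H](OC)C[C@H](C)[C@@H](O)c1cc(O)cc(N)c1 | intermediate
31 | CNP0366451.1, 19-membered anilide (2E,6S,7S,8E,10S,11R,12S,14S,15R) | CO[C@H]1C[C@H](C)[C@@H](O)c2cc(O)cc(c2)NC(=O)/C(C)=C/CC[C@H](OC)[C@@H](O)/C(C)=C/[C@H](C)[C@H]1O | target

## Step count and risk
Total steps: 14. Longest linear sequence: 13 (steps 1–10, 12–14); step 11 is a side branch.

**Most likely to fail, 1: step 14 (unprotected thioester-to-anilide macrolactamization).** The risks are O-acylation by the phenol or the C11/C15 hydroxyls and oligomerisation. The fallback sets out from 28 and comes back at 31, and replaces the protecting-group-free closure by a masked one. Compound 28 is persilylated (TESOTf, 2,6-lutidine, CH2Cl2, −78 °C) to the tetrakis(triethylsilyl) ether F1. Zn/NH4Cl reduction gives the silylated seco aniline thioester F2. This is cyclised under the same silver/HOAt activation, now with the aniline as the only nucleophile, to the tetrakis(triethylsilyl) macrolactam F3. HF·pyridine in THF/pyridine then releases 31.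

**Most likely to fail, 2: step 8 (crotylboration of a lactol under substrate control).** The risks are slow ring opening of 13, the modest reactivity of the pinacol boronate and incomplete substrate control at C10/C11. The fallback sets out from 12 and comes back at 16, and uses an open-chain, C15-protected aldehyde with a chiral reagent at −78 °C. Lactone 12 is opened with MeNH(OMe)·HCl/AlMe3 to the hydroxy Weinreb amide F4. Silylation (TESOTf, 2,6-lutidine) gives the C15 triethylsilyl ether F5. i-Bu2AlH at −78 °C gives the open-chain α-methoxy aldehyde F6. Brown crotylboration with borane 5 (made as in step 2) at −78 °C, which attacks the same Re face as in step 2 and is matched with the Felkin preference, gives the C15-silylated homoallylic alcohol F7. PPTS in MeOH removes the alkyl silyl ether, leaving the aryl one, and gives 16.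

**Most likely to fail, 3: step 12 (B-alkyl Suzuki coupling carrying a thioester, three free hydroxyls and an in-pot desilylation).** The risks are thioester hydrolysis or C–S insertion by palladium. The fallback sets out from 22 and 23 and comes back at 28, and installs the thioester after the cross-coupling. Triol 22 is hydroborated as before and the borane is coupled with the free acid 23 (as its caesium carboxylate; same catalyst and base, which also remove the aryl silyl ether) to give the seco nitro acid F8. F8 is then thioesterified chemoselectively with excess 24 (EDC, HOBt, no DMAP, so the hydroxyls are not acylated) to give 28.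

## Further compounds
F1 | step 14 | tetrakis(triethylsilyl) ether of 28 (O7, O11, O15 and phenol) | CC(=O)NCCSC(=O)/C(C)=C/CC[C@H](OC)[C@@H](O[Si](CC)(CC)CC)/C(C)=C/[C@H](C)[C@@H](O[Si](CC)(CC)CC)[C@@H](OC)C[C@H](C)[C@@H](O[Si](CC)(CC)CC)c1cc(O[Si](CC)(CC)CC)cc([N+](=O)[O-])c1
F2 | step 14 | silylated seco aniline thioester | CC(=O)NCCSC(=O)/C(C)=C/CC[C@H](OC)[C@@H](O[Si](CC)(CC)CC)/C(C)=C/[C@H](C)[C@@H](O[Si](CC)(CC)CC)[C@@H](OC)C[C@H](C)[C@@H](O[Si](CC)(CC)CC)c1cc(O[Si](CC)(CC)CC)cc(N)c1
F3 | step 14 | tetrakis(triethylsilyl) macrolactam | CO[C@H]1C[C@H](C)[C@@H](O[Si](CC)(CC)CC)c2cc(O[Si](CC)(CC)CC)cc(c2)NC(=O)/C(C)=C/CC[C@H](OC)[C@@H](O[Si](CC)(CC)CC)/C(C)=C/[C@H](C)[C@H]1O[Si](CC)(CC)CC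
F4 | step 8 | (2S,4S,5R)-5-ArTBS-5-hydroxy-N,2-dimethoxy-N,4-dimethylpentanamide | CON(C)C(=O)[C@@H](OC)C[C@H](C)[C@@H](O)c1cc(O[Si](C)(C)C(C)(C)C)cc([N+](=O)[O-])c1
F5 | step 8 | C15 triethylsilyl ether of F4 | CON(C)C(=O)[C@@H](OC)C[C@H](C)[C@@H](O[Si](CC)(CC)CC)c1cc(O[Si](C)(C)C(C)(C)C)cc([N+](=O)[O-])c1
F6 | step 8 | (2S,4S,5R)-5-ArTBS-2-methoxy-4-methyl-5-(triethylsilyloxy)pentanal | O=C[C@@H](OC)C[C@H](C)[C@@H](O[Si](CC)(CC)CC)c1cc(O[Si](C)(C)C(C)(C)C)cc([N+](=O)[O-])c1
F7 | step 8 | (3S,4R,5S,7S,8R)-8-ArTBS-5-methoxy-3,7-dimethyl-8-(triethylsilyloxy)oct-1-en-4-ol | C=C[C@H](C)[C@@H](O)[C@@H](OC)C[C@H](C)[C@@H](O[Si](CC)(CC)CC)c1cc(O[Si](C)(C)C(C)(C)C)cc([N+](=O)[O-])c1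
F8 | step 12 | seco nitro acid, free phenol (2E,6S,7S,8E,10S,11R,12S,14S,15R) | OC(=O)/C(C)=C/CC[C@H](OC)[C@@H](O)/C(C)=C/[C@H](C)[C@@H](O)[C@@H](OC)C[C@H](C)[C@@H](O)c1cc(O)cc([N+](=O)[O-])c1
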